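**Remark (assumption on the chemistry):** germacrane numbering (C1–C15) is used for all intermediates. The zinc allylation of step 17 is assumed to follow the syn course usual for 3-substituted 2-(alkoxycarbonyl)allylzinc reagents, so the lactone is closed with inversion at C6 (steps 18–19).

## Analysis of the target

The target is a furanoheliangolide. Its ten-membered carbocycle (C1–C10) is bridged by an oxygen from C10 to C3, so that O–C10–C1(=O)–C2=C3 form a 3(2H)-furanone. An α-methylene-γ-butyrolactone (O–C6, C7, C11=C13, C12=O) is trans-fused at C6–C7. The remaining ring alkene, C4=C5, is Z and carries the C4 methyl; with C2=C3 and the C1 ketone it forms a cross-conjugated vinylogous ester.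

Five contiguous stereocentres run from C6 to C10 (6R,7S,8S,9S,10S). H6 and H7 are trans, and the oxygens on C8, C9 and C10 all lie on one side of a Fischer projection drawn with C1 at the top (an L-ribo triad). C8/C9 are therefore an erythro diol, and C10 is quaternary with a methyl group.

The sensitive groups are two Michael acceptors (exocyclic methylene lactone, methacrylate) and two different esters on neighbouring secondary oxygens. These esters can migrate, and C12 can translactonise from O6 to O8. The difficulties are the strained, bridged medium ring with its Z alkene, the dense oxygenation, and the need to tell O8 from O9.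

The strategy rests on C1. It sits between the quaternary carbinol carbon C10 and the enol-ether bond C2=C3. That is the retron of a C10 hydroxyl adding across a C1-keto C2≡C3 ynone, and the ynone in turn comes from a non-enolisable C1 aldehyde and a C2 alkynyl nucleophile.

## Retrosynthetic reasoning

**Esters (36 ⇒ 35 ⇒ 34).** The two acyl groups are removed last-in, first-out: acetate from O9, then methacrylate from O8. O8 lies between two methine carbons and O9 is neopentyl-like next to C10, so the forward acylations follow the steric order. The first acyl group then sits on the oxygen it also prefers thermodynamically, which removes the driving force for migration.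

**Diol and furanone (34 ⇒ 33 ⇒ 31).** The 8,9-diol is masked as a cis-acetonide, which also keeps O8 and O9 away from the ynone. The O–C3 bond of 33 is cut to give the ynone 31 with O10 silylated. Forward, only O10 can be released, so only the 5-endo-dig closure is possible, and it releases the bending strain of the ring alkyne.

**C1–C2 (31 ⇒ 30 ⇒ 27, key).** The ring is opened between C1 and C2 to give the aldehyde/iodoalkyne 27. This is the only ring bond whose cleavage leaves every stereocentre of the target in an acyclic, chiral-pool-derived chain. C10 is quaternary, so the aldehyde cannot enolise. The forward chromium-mediated alkynyl addition must close a ten-membered ring and creates one carbinol centre that is oxidised away.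

**Functional handles (27 ⇒ 26 ⇒ 25).** The aldehyde is traced to a primary triethylsilyl ether and the iodoalkyne to a terminal alkyne. With O1 and O10 both as triethylsilyl ethers, a Swern oxidation can address the primary one selectively, so no separate deprotection is needed.

**Lactone and C6–C7 (25 ⇒ 24 ⇒ 23 ⇒ 21 + 5).** The C6–C7 bond is cut to an allylic bromide 21 and the (Z)-enynal 5. Zinc reagents of this type add through a chair with the C7 substituent axial and give the syn adduct 23. That is the C6 epimer of what a trans-lactone needs, so the lactone C–O bond is made with inversion (Mitsunobu closure of acid 24) rather than by direct acyl transfer. Facial control at C7 comes from the cis-dioxolane: the C9 side of the alkene is blocked by the C10 substituent.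

**Allylic bromide (21 ⇒ 20 ⇒ 17 + 18).** C7–C11 is cut to aldehyde 17 and a three-carbon acrylate unit from 18. The organoaluminium route to the hydroxy-acrylate is chosen over the amine-catalysed one because 17 is a cis-dioxolane carbaldehyde that can epimerise at C8 on long exposure to amine.

**Protecting pattern (17 ⇒ 16 ⇒ 15 ⇒ 14 ⇒ 13 ⇒ 12 ⇒ 11 ⇒ 10).** Lactone 10 holds O8 in the ring and leaves a secondary (O9) and a tertiary (O10) hydroxyl free. Each later decision uses a clear reactivity difference:
- acetate on the secondary O9, silyl on the tertiary O10;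
- hydride opens the lactone and removes the acetate;
- the primary O1 is silylated;
- the only remaining vicinal diol (O8/O9) takes the acetonide.

**Triad (10 ⇒ 9 ⇒ 8 ⇒ 7 ⇒ 6).** The C9 and C10 oxygens are removed to give butenolide 9, whose single stereocentre (C8) directs osmylation to the opposite face. Ring-closing metathesis of 8 and a one-carbon homologation of epoxide 6 complete the chain. The configuration of 6 maps directly onto C8.

**Enynal (5 ⇒ 4 ⇒ 2 + 3 ⇒ 1).** The C3–C4 bond is cut to vinyl iodide 2 and alkyne 3. The Z geometry of C4=C5 is fixed at the start by trans-hydroalumination of 1.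

## Alternatives that were turned down

**Alternative 1:** A furan spanning C3 and C6 (furanophane ketol A1) is the latent enedione. Anodic oxidation in methanol and mild acid would open it to the cis-enedione, and O10 would then close on the C3 carbonyl to give furanone A2.
- For: the oxidation needs no reagent beyond current. The furan delivers the Z geometry of C4=C5 automatically. Closure onto a ketone is geometrically easier than 5-endo-dig. No strained alkyne is involved. On these points it is as good as or better than the chosen route.
- Against: C6 emerges as a ketone, so its configuration must be re-made by a face-selective 1,2-reduction of an enone next to a second carbonyl. A2 carries only a CH2CO2Me arm, so lactonisation and α-methylenation by enolate chemistry come late, on a substrate with several acidic sites. O10 can also capture C6. A1 is itself a strained bridged furan whose ring closure the step does not solve.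
- Comparison: the chosen route keeps C6, C7 and the methylene lactone intact from the acyclic stage and spends its risk on one ring closure.

**Alternative 2:** The C8=C9 bond is formed by ring-closing metathesis of divinyl compound A3 to the bridged Z-alkene A4. The cis-diol is added afterwards by osmylation.
- For: ruthenium carbene catalysts tolerate the lactone and furanone. The only by-product is ethylene. No protecting groups are needed on O8/O9. In functional-group tolerance, and in avoiding stoichiometric CrCl2, it is superior.
- Against: one vinyl group sits on the quaternary C10, and medium-ring metathesis is reversible and prone to oligomers. The dihydroxylation of A4 must then pick one of five alkenes and one of two faces, with only the ring conformation as control element. O8 and O9 still have to be told apart afterwards.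
- Comparison: the chosen route takes C8, C9 and C10 from a butenolide osmylation of secure relative and absolute sense before any ring is closed.

**Alternative 3:** The nitrile oxide from enal oxime A5 adds to its own terminal alkyne to give isoxazole-bridged macrocycle A6. The isoxazole is later reduced and hydrolysed to the furanone.
- For: two bonds form in one metal-free step. The isoxazole is a robust, non-electrophilic furanone surrogate, and its unmasking is classical.
- Against: with a seven-atom tether the dipole normally reaches the near alkyne carbon, which gives the fused regioisomer rather than the required 3,5-bridged one. Dimerisation of the dipole competes at high dilution. A6 lacks the C13 methylene and needs several more steps (N–O cleavage, hydrolysis, cyclodehydration, methylenation).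
- Comparison: the chosen closure also builds a strained ring, but by end-on addition of a linear nucleophile to a carbonyl. The strain is then released in the very next bond-forming event.

Key step: step 22

## Route

Step 1
Reactants: 1 but-2-yn-1-ol
Product: 2 (Z)-3-iodobut-2-en-1-ol
Conditions: NaAlH2(OCH2CH2OCH3)2, THF, 0 °C → rt; then I2, −78 → 0 °C
Reagents that add atoms: iodine, II
Why: Alkoxide-directed trans-hydroalumination places aluminium on C3 anti to the new C–H bond and iodinolysis retains configuration, the standard route to (Z)-3-iodoallylic alcohols; this fixes the later C4=C5 geometry.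

Step 2
Reactants: 2 (Z)-3-iodobut-2-en-1-ol; 3 trimethylsilylacetylene
Product: 4 (Z)-3-methyl-5-(trimethylsilyl)pent-2-en-4-yn-1-ol
Conditions: Pd(PPh3)2Cl2 (2 mol%), CuI (4 mol%), Et3N, THF, rt
Reagents that add atoms: none
Why: Sonogashira coupling of a vinyl iodide is stereoretentive and tolerates the free allylic alcohol.

Step 3
Reactants: 4 (Z)-3-methyl-5-(trimethylsilyl)pent-2-en-4-yn-1-ol
Product: 5 (Z)-3-methyl-5-(trimethylsilyl)pent-2-en-4-ynal
Conditions: MnO2, CH2Cl2, rt
Reagents that add atoms: none
Why: Heterogeneous allylic oxidation under neutral conditions should give the (Z)-enal without isomerisation; the aldehyde is used directly in step 17.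

Step 4
Reactants: 6 (R)-benzyl glycidyl ether
Product: 7 (R)-1-(benzyloxy)but-3-en-2-ol
Conditions: Me3S+ I−, n-BuLi, THF, −10 °C → rt
Reagents that add atoms: trimethylsulfonium iodide, C[S+](C)C.[I-]
Why: Excess sulfonium methylide opens the epoxide at CH2 and the resulting sulfonium betaine eliminates Me2S (epoxide-to-allylic-alcohol homologation); the stereocentre, the future C8, is not touched.

Step 5
Reactants: 7 (R)-1-(benzyloxy)but-3-en-2-ol
Product: 8 (R)-1-(benzyloxy)but-3-en-2-yl 2-methylprop-2-enoate
Conditions: methacryloyl chloride, Et3N, DMAP (cat.), CH2Cl2, 0 °C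
Reagents that add atoms: methacryloyl chloride, C=C(C)C(Cl)=O
Why: Routine O-acylation of a secondary alcohol; it brings in C1, C10 and the C10 methyl.

Step 6
Reactants: 8 (R)-1-(benzyloxy)but-3-en-2-yl 2-methylprop-2-enoate
Product: 9 (R)-5-[(benzyloxy)methyl]-3-methylfuran-2(5H)-one
Conditions: (H2IMes)(PCy3)Cl2Ru=CHPh (second-generation Grubbs catalyst, 5 mol%), toluene, 80 °C, 0.01 M
Reagents that add atoms: none
Why: Ring-closing metathesis of allyl methacrylates to α-methyl butenolides is well established with this catalyst; five-ring closure and loss of ethylene drive it.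

Step 7
Reactants: 9 (R)-5-[(benzyloxy)methyl]-3-methylfuran-2(5H)-one
Product: 10 5-O-benzyl-2-C-methyl-L-ribono-1,4-lactone
Conditions: OsO4 (2 mol%), NMO, citric acid, t-BuOH/H2O, rt
Reagents that add atoms: N-methylmorpholine N-oxide, C[N+]1([O-])CCOCC1; water, O
Why: Catalytic syn-dihydroxylation (Upjohn conditions, citric acid for the electron-poor alkene) occurs on the ring face opposite the C5 benzyloxymethyl group, setting C9 and C10 cis to each other and trans to C7 (ribo).

Step 8
Reactants: 10 5-O-benzyl-2-C-methyl-L-ribono-1,4-lactone
Product: 11 3-O-acetyl-5-O-benzyl-2-C-methyl-L-ribono-1,4-lactone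
Conditions: Ac2O (1.2 equiv), pyridine, DMAP (cat.), CH2Cl2, 0 °C
Reagents that add atoms: acetic anhydride, CC(=O)OC(C)=O
Why: Acylation distinguishes the secondary O9 from the tertiary α-hydroxy-lactone O10, which does not react at 0 °C; C10 is quaternary, so no β-elimination is possible.

Step 9
Reactants: 11 3-O-acetyl-5-O-benzyl-2-C-methyl-L-ribono-1,4-lactone
Product: 12 3-O-acetyl-5-O-benzyl-2-C-methyl-2-O-(triethylsilyl)-L-ribono-1,4-lactone
Conditions: TESOTf, 2,6-lutidine, CH2Cl2, 0 °C → rt
Reagents that add atoms: triethylsilyl trifluoromethanesulfonate, CC[Si](CC)(CC)OS(=O)(=O)C(F)(F)F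
Why: Silyl triflates silylate tertiary alcohols; O10 is the only free hydroxyl.

Step 10
Reactants: 12 3-O-acetyl-5-O-benzyl-2-C-methyl-2-O-(triethylsilyl)-L-ribono-1,4-lactone
Product: 13 5-O-benzyl-2-C-methyl-2-O-(triethylsilyl)-L-ribitol
Conditions: LiAlH4, THF, −20 → 0 °C; aq. KNaC4H4O6 work-up
Reagents that add atoms: none
Why: Hydride reduction opens the lactone to the C1 primary and C8 secondary alcohols and removes the acetate in the same operation; the cold quench limits 1,2-silyl migration from the tertiary oxygen.

Step 11
Reactants: 13 5-O-benzyl-2-C-methyl-2-O-(triethylsilyl)-L-ribitol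
Product: 14 5-O-benzyl-2-C-methyl-1,2-bis-O-(triethylsilyl)-L-ribitol
Conditions: TESCl (1.05 equiv), imidazole, CH2Cl2, −78 → −30 °C
Reagents that add atoms: chlorotriethylsilane, CC[Si](Cl)(CC)CC
Why: Silyl chlorides react with the primary C1 hydroxyl in preference to the two secondary ones at low temperature; capping O1 prevents a competing 1,3-dioxane in step 12.

Step 12
Reactants: 14 5-O-benzyl-2-C-methyl-1,2-bis-O-(triethylsilyl)-L-ribitol
Product: 15 5-O-benzyl-3,4-O-isopropylidene-2-C-methyl-1,2-bis-O-(triethylsilyl)-L-ribitol
Conditions: 2-methoxypropene, PPTS (cat.), CH2Cl2, 0 °C; Et3N quench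
Reagents that add atoms: 2-methoxypropene, COC(C)=C
Why: The erythro O8/O9 diol is the only diol left and gives the cis-dioxolane; aprotic, weakly acidic conditions spare the primary silyl ether.

Step 13
Reactants: 15 5-O-benzyl-3,4-O-isopropylidene-2-C-methyl-1,2-bis-O-(triethylsilyl)-L-ribitol
Product: 16 3,4-O-isopropylidene-2-C-methyl-1,2-bis-O-(triethylsilyl)-L-ribitol
Conditions: H2 (1 atm), Pd/C, EtOAc, rt
Reagents that add atoms: none
Why: Hydrogenolysis of the benzyl ether in a neutral aprotic solvent leaves silyl ethers and the acetonide intact; no alkene is present yet.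

Step 14
Reactants: 16 3,4-O-isopropylidene-2-C-methyl-1,2-bis-O-(triethylsilyl)-L-ribitol
Product: 17 2,3-O-isopropylidene-4-C-methyl-4,5-bis-O-(triethylsilyl)-aldehydo-D-ribose
Conditions: Dess–Martin periodinane, NaHCO3, CH2Cl2, 0 °C → rt
Reagents that add atoms: none
Why: Buffered periodinane oxidation gives the α-alkoxy aldehyde (C7) without base and so without C8 epimerisation; a Swern oxidation is avoided here because it would also attack the primary silyl ether.

Step 15
Reactants: 17 2,3-O-isopropylidene-4-C-methyl-4,5-bis-O-(triethylsilyl)-aldehydo-D-ribose; 18 methyl propiolate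
Product: 20 Morita–Baylis–Hillman-type adduct (methyl 2-methylidene-3-hydroxy ester; C7 epimers), via vinylalane 19 (not isolated)
Conditions: i-Bu2AlH, NMO, THF, 0 °C, then 18; then 17, 0 °C → rt
Reagents that add atoms: none
Why: Conjugate hydroalumination of the propiolate gives the α-aluminoacrylate, which adds to aldehydes within hours (organoaluminium route to Morita–Baylis–Hillman adducts); this avoids days of amine exposure that could epimerise the cis-dioxolane aldehyde, and the C7 configuration is irrelevant.

Step 16
Reactants: 20 Morita–Baylis–Hillman-type adduct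
Product: 21 methyl (2Z)-2-(bromomethyl)-3-(dioxolanyl)prop-2-enoate (C7=C11 alkene; C13 bromide)
Conditions: NBS, Me2S, CH2Cl2, 0 °C → rt
Reagents that add atoms: N-bromosuccinimide, O=C1CCC(=O)N1Br
Why: The alkoxysulfonium salt of the allylic alcohol is displaced by bromide in SN2′ fashion; for ester adducts this gives the (2Z)-bromide (C8 cis to CH2Br), and the conditions are mild enough for the acetonide and silyl ethers.

Step 17
Reactants: 21 (2Z)-allylic bromide; 5 (Z)-3-methyl-5-(trimethylsilyl)pent-2-en-4-ynal
Product: 23 (6S,7S)-hydroxy ester (syn adduct), via allylzinc bromide 22 (not isolated)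
Conditions: Zn dust, THF/sat. aq. NH4Cl (4:1), 0 °C → rt
Reagents that add atoms: none
Why: Barbier allylation through a chair (Zimmerman–Traxler) transition state forms C6–C7 at the γ-carbon; with H8 eclipsing the alkene (allylic strain) the aldehyde approaches the face next to the ring oxygen O8, away from C9 and its cis C10 group, which sets C7 (S), and the C8 substituent cis to CH2Zn sits axial, which gives the syn C6 (S) carbinol; in the protic medium the hydroxy ester is not expected to lactonise.

Step 18
Reactants: 23 (6S,7S)-hydroxy ester
Product: 24 (6S,7S)-hydroxy acid with terminal alkyne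
Conditions: LiOH, THF/MeOH/H2O, 0 °C → rt; AcOH to pH 5, 0 °C
Reagents that add atoms: lithium hydroxide, [Li+].[OH-]
Why: Saponification of the methyl ester and protodesilylation of the alkyne occur together; the hindered silyl ethers tolerate mild base, and cold buffered acidification avoids acid-catalysed closure with retention.

Step 19
Reactants: 24 (6S,7S)-hydroxy acid
Product: 25 trans-lactone (6R,7S) with terminal alkyne; C8/C9 acetonide; O1 and O10 triethylsilyl
Conditions: PPh3, DIAD, toluene, −20 → 0 °C
Reagents that add atoms: none
Why: Mitsunobu lactonisation activates the C6 hydroxyl and the carboxylate displaces it in a 5-exo-tet SN2 reaction with inversion, converting the syn adduct into the trans-fused methylene lactone; attack at C4 (SN2′) would need a seven-membered ring.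

Step 20
Reactants: 25 trans-lactone with terminal alkyne
Product: 26 iodoalkyne lactone
Conditions: NIS, AgNO3 (10 mol%), acetone, rt, dark
Reagents that add atoms: N-iodosuccinimide, O=C1CCC(=O)N1I
Why: Silver-catalysed iodination of the terminal C–H via the silver acetylide is selective for the alkyne and neutral.

Step 21
Reactants: 26 iodoalkyne lactone
Product: 27 C1 aldehyde with O10 triethylsilyl ether, C8/C9 acetonide, trans-lactone and iodoalkyne
Conditions: (COCl)2, DMSO, CH2Cl2, −78 → −35 °C; Et3N, → 0 °C
Reagents that add atoms: none
Why: Under Swern conditions a primary triethylsilyl ether is cleaved by the chlorosulfonium salt and oxidised directly, while the hindered tertiary one survives; the aldehyde has no α-hydrogen, so Et3N cannot epimerise it.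

Step 22
Reactants: 27 aldehyde/iodoalkyne
Product: 30 ten-membered enyne propargylic alcohol (C1 epimers), via alkynylchromium dichloride 28 (not isolated), via chromium alkoxide 29 (not isolated)
Conditions: CrCl2 (10 equiv), NiCl2 (1 mol% of CrCl2), degassed THF, rt, 27 added over 12 h to 2 mM; aq. NH4Cl
Reagents that add atoms: none
Why: CrCl2 reduces NiCl2 to zerovalent nickel, which inserts into the C(sp)–I bond; the alkynyl group passes to trivalent chromium (28, two CrCl2 per C–I bond) and the linear, weakly basic alkynylchromium adds to the C1 aldehyde to give alkoxide 29, hydrolysed to 30 on work-up. The closest known reaction type is the Nozaki–Hiyama–Kishi coupling of alkynyl iodides with aldehydes, which has closed nine- and ten-membered enyne and enediyne carbocycles. The closure is 10-exo-trig: the C=O π bond lies outside the forming ring and the nucleophile arrives end-on, so only modest bending of C1–C2≡C3–C4 is needed. The new C1 centre is governed by the ring conformation and by approach anti to the C10–O bond (Felkin-type); a mixture is acceptable because C1 becomes a ketone in step 23. Three selectivities are needed: C–I activation over the enoate and lactone (nickel catalysis; both are inert to divalent and trivalent chromium), addition over enolisation (C10 is quaternary), and cyclisation over oligomerisation (slow addition at high dilution, and the (Z)-alkene, trans-lactone and cis-dioxolane each impose a turn toward C1).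

Step 23
Reactants: 30 ten-membered enyne propargylic alcohol
Product: 31 ten-membered ynone
Conditions: Dess–Martin periodinane, NaHCO3, CH2Cl2, 0 °C → rt
Reagents that add atoms: none
Why: Neutral oxidation of the propargylic alcohol; both C1 epimers converge on one ynone.

Step 24
Reactants: 31 ten-membered ynone
Product: 33 furanone acetonide, via hydroxy ynone 32 (not isolated)
Conditions: HF·pyridine, pyridine, THF, 0 °C → rt; then Ph3PAuNTf2 (5 mol%), toluene, rt
Reagents that add atoms: none
Why: Fluoride removes the only silyl ether; the freed C10 hydroxyl adds to C3 of the ynone by 5-endo-dig oxa-Michael closure (the known monovalent-gold cyclisation of γ-hydroxy alkynones to 3(2H)-furanones), and rehybridisation of C2 and C3 releases the bending strain of the ring alkyne.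

Step 25
Reactants: 33 furanone acetonide
Product: 34 8,9-diol
Conditions: TFA/H2O (9:1), 0 °C
Reagents that add atoms: none
Why: Acetal hydrolysis; the vinylogous ester and the lactone tolerate brief cold aqueous acid, which also does not promote translactonisation.

Step 26
Reactants: 34 8,9-diol
Product: 35 8-O-methacryloyl-9-ol
Conditions: methacrylic anhydride (1.1 equiv), Et3N, DMAP (cat.), CH2Cl2, −40 → −20 °C
Reagents that add atoms: methacrylic anhydride, C=C(C)C(=O)OC(=O)C(C)=C
Why: DMAP-catalysed acylation should favour O8 (between two methines) over O9 (neopentyl-like, next to quaternary C10); the acyl group lands on the oxygen it also prefers at equilibrium, so migration has no driving force.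

Step 27
Reactants: 35 8-O-methacryloyl-9-ol
Product: 36 CNP0365569.2 (target)
Conditions: Ac2O, pyridine, DMAP, CH2Cl2, rt
Reagents that add atoms: acetic anhydride, CC(=O)OC(C)=O
Why: Acetylation of the one remaining, hindered hydroxyl under DMAP catalysis; no other nucleophilic site is left.

## Compound list

1 | but-2-yn-1-ol | CC#CCO | starting material
2 | (Z)-3-iodobut-2-en-1-ol | OC/C=C(/C)I | intermediate
3 | trimethylsilylacetylene | C#C[Si](C)(C)C | starting material
4 | (Z)-3-methyl-5-(trimethylsilyl)pent-2-en-4-yn-1-ol | OC/C=C(/C)C#C[Si](C)(C)C | intermediate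
5 | (Z)-3-methyl-5-(trimethylsilyl)pent-2-en-4-ynal | O=C/C=C(/C)C#C[Si](C)(C)C | intermediate
6 | (R)-benzyl glycidyl ether | C1O[C@H]1COCc1ccccc1 | starting material
7 | (R)-1-(benzyloxy)but-3-en-2-ol | C=C[C@@H](O)COCc1ccccc1 | intermediate
8 | (R)-1-(benzyloxy)but-3-en-2-yl 2-methylprop-2-enoate | C=C(C)C(=O)O[C@H](C=C)COCc1ccccc1 | intermediate
9 | (R)-5-[(benzyloxy)methyl]-3-methylfuran-2(5H)-one | CC1=C[C@H](COCc2ccccc2)OC1=O | intermediate
10 | 5-O-benzyl-2-C-methyl-L-ribono-1,4-lactone, (3S,4S,5S)-5-[(benzyloxy)methyl]-3,4-dihydroxy-3-methyloxolan-2-one | O=C1O[C@@H](COCc2ccccc2)[C@H](O)[C@]1(C)O | intermediate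
11 | 3-O-acetyl-5-O-benzyl-2-C-methyl-L-ribono-1,4-lactone (acetate on O9) | O=C1O[C@@H](COCc2ccccc2)[C@H](OC(C)=O)[C@]1(C)O | intermediate
12 | 3-O-acetyl-5-O-benzyl-2-C-methyl-2-O-(triethylsilyl)-L-ribono-1,4-lactone | O=C1O[C@@H](COCc2ccccc2)[C@H](OC(C)=O)[C@]1(C)O[Si](CC)(CC)CC | intermediate
13 | 5-O-benzyl-2-C-methyl-2-O-(triethylsilyl)-L-ribitol (O1, O8, O9 free) | OC[C@@](C)(O[Si](CC)(CC)CC)[C@@H](O)[C@@H](O)COCc1ccccc1 | intermediate
14 | 5-O-benzyl-2-C-methyl-1,2-bis-O-(triethylsilyl)-L-ribitol | CC[Si](CC)(CC)OC[C@@](C)(O[Si](CC)(CC)CC)[C@@H](O)[C@@H](O)COCc1ccccc1 | intermediate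
15 | 5-O-benzyl-3,4-O-isopropylidene-2-C-methyl-1,2-bis-O-(triethylsilyl)-L-ribitol | CC[Si](CC)(CC)OC[C@@](C)(O[Si](CC)(CC)CC)[C@H]1OC(C)(C)O[C@H]1COCc1ccccc1 | intermediate
16 | 3,4-O-isopropylidene-2-C-methyl-1,2-bis-O-(triethylsilyl)-L-ribitol (C7 alcohol) | CC[Si](CC)(CC)OC[C@@](C)(O[Si](CC)(CC)CC)[C@H]1OC(C)(C)O[C@H]1CO | intermediate
17 | 2,3-O-isopropylidene-4-C-methyl-4,5-bis-O-(triethylsilyl)-aldehydo-D-ribose (C7 aldehyde) | CC[Si](CC)(CC)OC[C@@](C)(O[Si](CC)(CC)CC)[C@H]1OC(C)(C)O[C@H]1C=O | intermediate
18 | methyl propiolate | C#CC(=O)OC | starting material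
19 | [1-(methoxycarbonyl)vinyl]diisobutylaluminium (vinylalane, not isolated) | C=C(C(=O)OC)[Al](CC(C)C)CC(C)C | intermediate
20 | Morita–Baylis–Hillman-type adduct of 17: methyl 2-methylidene-3-hydroxy ester, C7 carbinol as both epimers | CC[Si](CC)(CC)OC[C@@](C)(O[Si](CC)(CC)CC)[C@H]1OC(C)(C)O[C@H]1C(O)C(=C)C(=O)OC | intermediate
21 | methyl (2Z)-2-(bromomethyl)-3-(dioxolanyl)prop-2-enoate (C7=C11, C13 bromide) | CC[Si](CC)(CC)OC[C@@](C)(O[Si](CC)(CC)CC)[C@H]1OC(C)(C)O[C@H]1/C=C(\CBr)C(=O)OC | intermediate
22 | allylzinc bromide from 21 (not isolated) | CC[Si](CC)(CC)OC[C@@](C)(O[Si](CC)(CC)CC)[C@H]1OC(C)(C)O[C@H]1/C=C(\C[Zn]Br)C(=O)OC | intermediate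
23 | (6S,7S)-hydroxy ester, syn adduct (C12 methyl ester, C11=C13, C6 hydroxyl, (Z)-C4=C5, silylalkyne) | CC[Si](CC)(CC)OC[C@@](C)(O[Si](CC)(CC)CC)[C@H]1OC(C)(C)O[C@H]1[C@@H](C(=C)C(=O)OC)[C@@H](O)/C=C(/C)C#C[Si](C)(C)C | intermediate
24 | (6S,7S)-hydroxy acid with terminal alkyne | CC[Si](CC)(CC)OC[C@@](C)(O[Si](CC)(CC)CC)[C@H]1OC(C)(C)O[C@H]1[C@@H](C(=C)C(O)=O)[C@@H](O)/C=C(/C)C#C | intermediate
25 | (6R,7S)-trans-α-methylene lactone with terminal alkyne | CC[Si](CC)(CC)OC[C@@](C)(O[Si](CC)(CC)CC)[C@H]1OC(C)(C)O[C@H]1[C@H]2C(=C)C(=O)O[C@@H]2/C=C(/C)C#C | intermediate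
26 | iodoalkyne lactone | CC[Si](CC)(CC)OC[C@@](C)(O[Si](CC)(CC)CC)[C@H]1OC(C)(C)O[C@H]1[C@H]2C(=C)C(=O)O[C@@H]2/C=C(/C)C#CI | intermediate
27 | C1 aldehyde/iodoalkyne (precursor of the key step) | O=C[C@@](C)(O[Si](CC)(CC)CC)[C@H]1OC(C)(C)O[C@H]1[C@H]2C(=C)C(=O)O[C@@H]2/C=C(/C)C#CI | intermediate
28 | alkynylchromium dichloride (trivalent chromium, not isolated) | O=C[C@@](C)(O[Si](CC)(CC)CC)[C@H]1OC(C)(C)O[C@H]1[C@H]2C(=C)C(=O)O[C@@H]2/C=C(/C)C#C[Cr](Cl)Cl | intermediate
29 | chromium alkoxide of 30 (not isolated) | CC1(C)O[C@H]2[C@H]3C(=C)C(=O)O[C@@H]3/C=C(/C)C#CC(O[Cr](Cl)Cl)[C@@](C)(O[Si](CC)(CC)CC)[C@H]2O1 | intermediate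
30 | ten-membered enyne propargylic alcohol, (1RS) | CC1(C)O[C@H]2[C@H]3C(=C)C(=O)O[C@@H]3/C=C(/C)C#CC(O)[C@@](C)(O[Si](CC)(CC)CC)[C@H]2O1 | intermediate
31 | ten-membered ynone | CC1(C)O[C@H]2[C@H]3C(=C)C(=O)O[C@@H]3/C=C(/C)C#CC(=O)[C@@](C)(O[Si](CC)(CC)CC)[C@H]2O1 | intermediate
32 | α′-hydroxy ynone (not isolated) | CC1(C)O[C@H]2[C@H]3C(=C)C(=O)O[C@@H]3/C=C(/C)C#CC(=O)[C@@](C)(O)[C@H]2O1 | intermediate
33 | furanone acetonide | CC1(C)O[C@H]2[C@H]3C(=C)C(=O)O[C@@H]3/C=C(/C)C3=CC(=O)[C@@](C)(O3)[C@H]2O1 | intermediate
34 | 8,9-diol | O[C@H]1[C@H]2C(=C)C(=O)O[C@@H]2/C=C(/C)C2=CC(=O)[C@@](C)(O2)[C@H]1O | intermediate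
35 | 8-O-methacryloyl-9-ol | C=C(C)C(=O)O[C@H]1[C@H]2C(=C)C(=O)O[C@@H]2/C=C(/C)C2=CC(=O)[C@@](C)(O2)[C@H]1O | intermediate
36 | CNP0365569.2 | C=C(C)C(=O)O[C@H]1[C@H]2C(=C)C(=O)O[C@@H]2/C=C(/C)C2=CC(=O)[C@@](C)(O2)[C@H]1OC(C)=O | target

## Step count and least certain steps

Total: 27 steps. Longest linear sequence: 24 steps (6 → 36, steps 4–27). The enynal branch (steps 1–3) joins at step 17.

**Step 22 (key).** The most likely failure is that intermolecular addition, or protonation and reduction of the alkynylchromium, outruns ring closure. The closing transition state must bend the C1–C2≡C3–C4 unit, and C–I activation is slow at 2 mM. The fallback changes how the nucleophile is made and which precursor is cyclised. It sets out from 25: Swern oxidation of the primary silyl ether, without prior iodination, gives the terminal-alkyne aldehyde F1. F1 is treated at 2 mM in toluene with Zn(OTf)2 and i-Pr2NEt. This zincates the terminal C–H reversibly (known for additions of terminal alkynes to α-branched aldehydes), so the acetylide concentration stays low and unreacted material is not destroyed. The zinc acetylide adds to the non-enolisable aldehyde and gives 30, where the route is rejoined.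

**Step 17.** The most likely failure is erosion of selectivity in the allylzinc addition. The reagent may equilibrate between its two alkene geometries and give a mixed C6 configuration, and facial discrimination at C7 rests on the dioxolane alone. The fallback makes the route independent of the C6 outcome. It sets out from 21 and 5: the anti adduct F2 (6R,7S), separated from 23, is lactonised with retention (PPTS, toluene, 40 °C) to the silylalkyne trans-lactone F3. AgNO3-catalysed iododesilylation with N-iodosuccinimide in DMF converts F3 directly into 26. Both C6 epimers therefore reach the same trans-lactone series, one by invertive and one by retentive closure. A wrong C7 epimer is not rescued by this fallback and would have to be separated.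

**Step 19.** The most likely failure is loss of stereochemical fidelity in the invertive closure. The allylic alkoxyphosphonium ion may ionise, or the acid may be activated instead of the alcohol; both lead to retention and the cis-lactone. The fallback separates inversion from ring closure. It sets out from 23: intermolecular Mitsunobu esterification with 4-nitrobenzoic acid gives the inverted ester F4. K2CO3 in methanol removes the nitrobenzoate and the C-silyl group to give the (6R)-hydroxy ester F5. F5 closes with retention (PPTS) to 25.

**Step 24.** The most likely failure is diversion of the liberated hydroxy ynone before closure, by hydration or addition of external nucleophiles to the strained triple bond or by gold-induced isomerisation of the (Z)-enyne. The fallback replaces 5-endo-dig closure by addition–elimination. It sets out from 31: PBu3-catalysed conjugate addition of methanol gives the β-methoxy enone F6 with the silyl ether still in place. HF·pyridine and then catalytic TsOH free O10, which attacks the O-protonated vinylogous ester at C3 and expels methanol to give 33.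

**Step 26.** The most likely failure is incomplete discrimination between the two secondary hydroxyls, acyl migration between O8 and O9, or base-induced translactonisation of C12 from O6 to O8. The fallback reverses the order of acylation under base-free conditions. It sets out from 34: trimethyl orthoacetate with PPTS gives the cyclic orthoacetate F7. Mild aqueous acid should open F7 to the monoacetate on the more hindered oxygen, the 9-acetate F8. Methacrylic anhydride with catalytic Sc(OTf)3 then acylates O8 and gives 36.

## Further compounds

F1 | step 22 | terminal-alkyne C1 aldehyde | O=C[C@@](C)(O[Si](CC)(CC)CC)[C@H]1OC(C)(C)O[C@H]1[C@H]2C(=C)C(=O)O[C@@H]2/C=C(/C)C#C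
F2 | step 17 | (6R,7S)-hydroxy ester, anti adduct with silylalkyne | CC[Si](CC)(CC)OC[C@@](C)(O[Si](CC)(CC)CC)[C@H]1OC(C)(C)O[C@H]1[C@@H](C(=C)C(=O)OC)[C@H](O)/C=C(/C)C#C[Si](C)(C)C
F3 | step 17 | trans-lactone with silylalkyne | CC[Si](CC)(CC)OC[C@@](C)(O[Si](CC)(CC)CC)[C@H]1OC(C)(C)O[C@H]1[C@H]2C(=C)C(=O)O[C@@H]2/C=C(/C)C#C[Si](C)(C)C
F4 | step 19 | (6R)-4-nitrobenzoate of the hydroxy ester | CC[Si](CC)(CC)OC[C@@](C)(O[Si](CC)(CC)CC)[C@H]1OC(C)(C)O[C@H]1[C@@H](C(=C)C(=O)OC)[C@H](OC(=O)c1ccc(cc1)[N+](=O)[O-])/C=C(/C)C#C[Si](C)(C)C
F5 | step 19 | (6R,7S)-hydroxy ester with terminal alkyne | CC[Si](CC)(CC)OC[C@@](C)(O[Si](CC)(CC)CC)[C@H]1OC(C)(C)O[C@H]1[C@@H](C(=C)C(=O)OC)[C@H](O)/C=C(/C)C#C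
F6 | step 24 | β-methoxy enone (C3 methoxy, C2=C3) | CC1(C)O[C@H]2[C@H]3C(=C)C(=O)O[C@@H]3/C=C(/C)C(OC)=CC(=O)[C@@](C)(O[Si](CC)(CC)CC)[C@H]2O1
F7 | step 26 | 8,9-cyclic methyl orthoacetate | COC1(C)O[C@H]2[C@H]3C(=C)C(=O)O[C@@H]3/C=C(/C)C3=CC(=O)[C@@](C)(O3)[C@H]2O1
F8 | step 26 | 9-O-acetyl-8-ol | O[C@H]1[C@H]2C(=C)C(=O)O[C@@H]2/C=C(/C)C2=CC(=O)[C@@](C)(O2)[C@H]1OC(C)=O
A1 | alternative 1 | furan-bridged (C3–C6) macrocyclic ketol | COC(=O)C[C@H]1c2cc(C)c(o2)CC(=O)[C@@](C)(O)[C@H]2OC(C)(C)O[C@@H]12
A2 | alternative 1 | bridged furanone with (Z)-C4=C5 and C6 ketone | COC(=O)C[C@H]1C(=O)/C=C(/C)C2=CC(=O)[C@@](C)(O2)[C@H]2OC(C)(C)O[C@@H]12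
A3 | alternative 2 | C7,C10-divinyl furanone lactone | C=C[C@H]1C(=C)C(=O)O[C@@H]1/C=C(/C)C1=CC(=O)[C@](C)(C=C)O1
A4 | alternative 2 | bridged macrocycle with (Z)-C8=C9 | C=C1C(=O)O[C@@H]2/C=C(/C)C3=CC(=O)[C@@](C)(O3)/C=C\[C@@H]12
A5 | alternative 3 | enal oxime with C10 ethynyl carbinol | C#C[C@@](C)(O)[C@H]1OC(C)(C)O[C@H]1[C@H]2CC(=O)O[C@@H]2/C=C(/C)C=NO
A6 | alternative 3 | isoxazole-bridged ten-membered carbocycle | CC1(C)O[C@H]2[C@H]3CC(=O)O[C@@H]3/C=C(/C)c3cc(on3)[C@@](C)(O)[C@H]2O1
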